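Don't plan ash on birch's 81.4 % at 28 min, as you suggested. Birch turned that share of a smaller charge with the same Xc.

| flask | Xa | Xc | Xp | time |
|---|---|---|---|---|
| cedar | 150 mM | 12.0 mM |  |  |
| alder | 75.0 mM | 12.0 mM |  |  |
| larch | 150 mM | 12.0 mM | 45.0 mM |  |
| birch | 150 mM | 36.0 mM |  |  |
| ash | 300 mM | 36.0 mM |  | 28 min |

| cedar run: time / min | cedar run: [Xp] / mM | alder run: time / min | alder run: [Xp] / mM | larch run: time / min | larch run: [Xp] / mM | birch run: time / min | birch run: [Xp] / mM |
|---|---|---|---|---|---|---|---|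
| 1.1 | 5.1 | 1.1 | 3.0 | 1.1 | 48.9 | 1.1 | 12.3 |
| 1.8 | 7.1 | 1.8 | 5.0 | 1.8 | 53.3 | 1.8 | 18.6 |
| 2.8 | 12.8 | 2.8 | 8.7 | 2.8 | 57.2 | 2.8 | 27.7 |
| 4.4 | 15.3 | 4.4 | 12.9 | 4.4 | 60.9 | 4.4 | 41.8 |
| 7.0 | 25.5 | 7.0 | 18.9 | 7.0 | 70.5 | 7.0 | 60.2 |
| 11 | 35.4 | 11 | 25.6 | 11 | 82.3 | 11 | 83.2 |
| 18 | 52.9 | 18 | 33.3 | 18 | 96.3 | 18 | 109.4 |
| 28 | 64.2 | 28 | 38.5 | 28 | 110.4 | 28 | 122.1 |

(standard deviation of a reading: 1 mM)

- Overall: Xa -> Xp, with Xc as catalyst.
- Constant volume, constant temperature.
- A reading of a species includes what of it is bound.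
- An order is taken over about fifteen percent of the charge, up and down.

* reaction order in [Xa] at the outset, round the charge of the cedar run, defined at two percent of the Xa turned into Xp (one fixed amount of Xp, the same in the runs compared)
* reaction order in [Xc] at the outset, round the charge of the cedar run, defined at two percent of the Xa turned into Xp
* Xp in the ash run at 28 min, as a share of the Xa charged

Reckon in depth, not in share. Cedar has 42.8 % turned at 28 min, so its depth is 0.559, depth being the natural log of the charge over the charge less the Xp made. It is a yardstick and no rate law, and unlike a share it has no ceiling at full turnover.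

The other two plain runs at the same time:

alder depth = 0.720

birch depth = 1.68

Birch over cedar is 3.01 in depth, for 3.00 in Xc. So depth follows Xc in these readings. Seeded larch, counting the Xp made, stands at 0.573, so I leave added Xp out.

Ash is birch with the Xa doubled, as cedar is alder with the Xa doubled. I assume that step costs the same factor at both levels of Xc:

ash depth = birch × cedar / alder = 1.30

ash share = 72.9 %

The forecast gave an order of 0.42 in Xa, 0.87 in Xc and 65 % for ash, holding that “the catalyst is dying, perhaps more slowly when saturated”, and my share stands above its figure.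

The flask gives orders of 0.26 in Xa and 0.94 in Xc, and 74.9 % for ash, a depth of 1.38 against my 1.30.

    2 Xc ⇌ Xc2, settled at all times (554.0 M⁻¹)
    Xc + Xa → Xp + Xc (33.90 M⁻¹ min⁻¹)
    Xc → G (0.5244 min⁻¹)
    Xc + Xa ⇌ Xc.Xa, settled at all times (81.10 M⁻¹)

Two things acting together hold ash down: Xc tied up as Xc.Xa and Xc gone to G. The ash run without the tying up reaches 90.1 %, a depth of 2.31, and the one without G reaches 88.8 %. Seeded larch keeps cedar's pace in depth: it makes 0.288 at 11.2 min, cedar makes the same at 11.2 min, and at 28 min larch stands at 0.573 against cedar's 0.559.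

The runs are simulated for an exercise, and the scatter is random.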